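Numbering (germacranolide): C1 ketone, C4–C5 epoxide, C6 lactone CH–O, C7 spiro carbon, C8 ester carbon, C9 CH2, C10 methyl-bearing ether carbon, C11–C13 methylene lactone, C14/C15 methyls. Cuts, in retro order: C8 ester; lactone carbonyl C12 (CO); epoxide O; C4=C5 (metathesis); C1–C2 and C5–C6 (organometallic additions); then C9–C10 and C7–C8 of the oxolane.
Enabling feature: the oxolane oxygen lies between the two fully substituted carbons C7 and C10, and C10 is alpha to the C1 ketone. C10–O–C7 is therefore the retron of a ketone-stabilised carbonyl ylide (diazo carbon C10, ketone oxygen on C7), and C8(O)–C9 is a vinyl ether.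
Forward: a rhodium-catalysed carbonyl-ylide (3+2) cycloaddition builds the oxolane inside a temporary six-membered ring (C10–C1–C2–C6–C7–O). That ring is then cut between C2 and C6 (C2 leaves as formic acid), giving a cis-2,5-disubstituted oxolane with a C1 acyl group and a C6 aldehyde.
Chains are added at C6 (vinyl = C5) and C1 (C2–C4), the ten-membered carbocycle is closed at C4=C5 (Z), the epoxide is delivered from the C6 hydroxyl, the methylene lactone is made from the C7 alkyne with CO, and C8 is acylated last.
Stereochemistry: C7, C8, C10 from the chiral rhodium catalyst (exo approach); C6 from Felkin–Anh addition next to C7; C4/C5 from hydroxyl-directed epoxidation of the macrocyclic Z-alkene before the lactone locks the ring.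

Key step: step 4

Assumption: the sense of induction of Rh2(S-TCPTTL)4 on ylide 10 is taken to parallel its behaviour with related six-membered carbonyl ylides and vinyl ethers, giving (1R,5S,6S)-11; if it proves opposite, the enantiomeric catalyst is used.

Step 1
Reactants: 1 (4-methoxyphenyl)methanol; 2 ethenyl acetate (2 equiv)
Product: 3 1-[(ethenyloxy)methyl]-4-methoxybenzene (4-methoxybenzyl vinyl ether)
Conditions: [Ir(cod)Cl]2 (1 mol %), Na2CO3 (0.6 equiv), toluene, 100 °C
Reagents that add atoms: none
Why: Iridium-catalysed transfer vinylation of an alcohol by a vinyl ester (addition–elimination at the vinyl group) should give the vinyl ether; no stereocentre is formed.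

Step 2
Reactants: 4 ethynyltri(propan-2-yl)silane; 5 oxolane-2,5-dione (succinic anhydride)
Product: 7 4-oxo-6-[tri(propan-2-yl)silyl]hex-5-ynoic acid, via lithium silylacetylide 6 (not isolated)
Conditions: n-BuLi, THF, −78 °C; then added to 5, THF, −78 °C; aq. HCl work-up
Reagents that add atoms: none
Why: Acylation of a lithium acetylide by a cyclic anhydride should stop at the ynone because the carboxylate that forms deactivates the product toward a second addition; no stereocentre.

Step 3
Reactants: 7 4-oxo-6-[tri(propan-2-yl)silyl]hex-5-ynoic acid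
Product: 9 7-diazo-1-[tri(propan-2-yl)silyl]oct-1-yne-3,6-dione, via mixed carbonic anhydride 8 (not isolated)
Conditions: i-BuOCOCl, N-methylmorpholine, THF, −15 °C; then CH3CHN2 (Et2O solution, freshly made from N-ethyl-N-nitrosourea and KOH), 0 °C
Reagents that add atoms: diazoethane CC=[N+]=[N-]
Why: C-acylation of a diazoalkane by a mixed anhydride (diazo ketone synthesis of the Arndt–Eistert type) should give the 2-diazo-3-ketone, the bulky silyl cap keeping the ynone out of a dipolar cycloaddition with diazoethane; no stereocentre.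

Step 4
Reactants: 9 7-diazo-1-[tri(propan-2-yl)silyl]oct-1-yne-3,6-dione; 3 4-methoxybenzyl vinyl ether (3 equiv)
Product: 11 (1R,5S,6S)-6-[(4-methoxyphenyl)methoxy]-1-methyl-5-{[tri(propan-2-yl)silyl]ethynyl}-8-oxabicyclo[3.2.1]octan-2-one (6-exo ether), via carbonyl ylide 10 (not isolated)
Conditions: Rh2(S-TCPTTL)4, dirhodium tetrakis[N-tetrachlorophthaloyl-(S)-tert-leucinate] (1 mol %), PhCF3, 0 °C, slow addition of 9 to catalyst and 3
Reagents that add atoms: none
Why: The chiral dirhodium carboxylate turns 9 into a rhodium carbenoid at C10, which is captured by the lone pair of the C7 ynone oxygen to give the six-membered, rhodium-associated carbonyl ylide 10, and a concerted suprafacial (3+2) cycloaddition with the electron-rich alkene of 3 then forms C9–C10 and C8–C7. The closest known reaction type is the dirhodium-catalysed tandem carbonyl-ylide formation/intermolecular cycloaddition of diazo diketones with vinyl ethers, including its enantioselective form with this catalyst class. Ring closures: the temporary oxanone ring closes by oxygen-to-carbenoid attack (six-membered ylide formation) and the oxolane by the (3+2) cycloaddition across C10–O–C7, together giving the 8-oxabicyclo[3.2.1]octanone. Stereocentres: C7 and C10 are tied cis by the bicycle and their absolute sense should be set by the carboxylate ligands of the rhodium-bound ylide, while C8 should be set by exo approach of the vinyl ether with its alkoxy group pointing away from the C1–C2–C6 bridge. The step needs regioselectivity (the unsubstituted vinyl carbon must bond to C10, the ylide carbon next to the C1 carbonyl, as expected for monosubstituted alkenes with such ylides) and chemoselectivity for ylide formation over 1,2-hydride shift from C14, cyclopropanation of 3 or attack on the alkyne; the six-membered delivery of the ketone oxygen, the low temperature and the bulky silyl cap should secure these.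

Step 5
Reactants: 11 the cycloadduct
Product: 13 (1R,5S,6S)-6-[(4-methoxyphenyl)methoxy]-1-methyl-5-{[tri(propan-2-yl)silyl]ethynyl}-8-oxabicyclo[3.2.1]oct-3-en-2-one, via trimethylsilyl enol ether 12 (not isolated)
Conditions: LiN(SiMe3)2, Me3SiCl, THF, −78 °C; then Pd(OAc)2 (1.05 equiv), MeCN, rt
Reagents that add atoms: none
Why: Saegusa–Ito oxidation: the ketone can enolise only toward C2 because C10 is quaternary, and palladium diacetate should dehydrosilylate the silyl enol ether to the C2=C6 enone without touching the existing stereocentres.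

Step 6
Reactants: 13 the enone
Product: 15 (2R,4S,5S)-5-formyl-4-[(4-methoxyphenyl)methoxy]-2-methyl-5-{[tri(propan-2-yl)silyl]ethynyl}oxolane-2-carboxylic acid, via exo-cis diol 14 (not isolated)
Conditions: OsO4 (2 mol %), NaIO4 (4 equiv), 2,6-lutidine, 1,4-dioxane/H2O, rt
Reagents that add atoms: osmium tetroxide O=[Os](=O)(=O)=O; sodium periodate [Na+].[O-]I(=O)(=O)=O; water O
Why: Lemieux–Johnson cleavage: dihydroxylation of the C2=C6 alkene followed by two periodate (Malaprade) cleavages, of the diol and of the resulting alpha-keto aldehyde, should leave C6 as the aldehyde and C1 as the acid while C2 departs as formic acid; C7 and C10 are quaternary and cannot epimerise.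

Step 7
Reactants: 15 the aldehyde acid
Product: 16 (2R,4S,5S)-5-formyl-N-methoxy-4-[(4-methoxyphenyl)methoxy]-N,2-dimethyl-5-{[tri(propan-2-yl)silyl]ethynyl}oxolane-2-carboxamide
Conditions: MeNHOMe·HCl, EDC·HCl, N-methylmorpholine, CH2Cl2, 0 °C to rt
Reagents that add atoms: N,O-dimethylhydroxylamine hydrochloride CNOC.Cl
Why: Carbodiimide amidation should turn the acid into the Weinreb amide and leave the hindered, non-enolisable aldehyde free; no stereocentre changes.

Step 8
Reactants: 16 the Weinreb amide aldehyde; 17 iodoethene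
Product: 18 (2R,4S,5S)-N-methoxy-4-[(4-methoxyphenyl)methoxy]-N,2-dimethyl-5-{(1R)-1-[(triethylsilyl)oxy]prop-2-en-1-yl}-5-{[tri(propan-2-yl)silyl]ethynyl}oxolane-2-carboxamide
Conditions: CrCl2 (15 mol %), NiCl2 (2 mol %), Mn powder (2 equiv), Et3SiCl (2.5 equiv), DME/DMF, rt
Reagents that add atoms: chlorotriethylsilane CC[Si](Cl)(CC)CC
Why: Chromium-catalysed Nozaki–Hiyama–Kishi vinylation (manganese metal regenerates divalent chromium, the silyl chloride frees the alkoxide) should add the vinyl group to the aldehyde only and release the silyl ether directly; C6 should be set by Felkin–Anh attack anti to the C7–O bond, with the slim alkynyl group as the small substituent.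

Step 9
Reactants: 18 the allylic silyl ether; 19 4-bromo-2-methylbut-1-ene
Product: 21 1-[(2R,4S,5S)-4-[(4-methoxyphenyl)methoxy]-2-methyl-5-{(1R)-1-[(triethylsilyl)oxy]prop-2-en-1-yl}-5-{[tri(propan-2-yl)silyl]ethynyl}oxolan-2-yl]-4-methylpent-4-en-1-one, via Grignard reagent 20 (not isolated)
Conditions: Mg, THF, rt (19 to 20); then 18, THF, 0 °C to rt; aq. NH4Cl
Reagents that add atoms: none
Why: Weinreb ketone synthesis: the chelated tetrahedral adduct should persist until work-up, so the Grignard reagent adds once to give the C1 ketone, and the silyl ether on O6 keeps that ketone from closing a hemiketal; no stereocentre changes.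

Step 10
Reactants: 21 the diene ketone
Product: 22 (1R,5Z,7R,8S,9S)-9-[(4-methoxyphenyl)methoxy]-1,5-dimethyl-7-[(triethylsilyl)oxy]-8-{[tri(propan-2-yl)silyl]ethynyl}-11-oxabicyclo[6.2.1]undec-5-en-2-one
Conditions: second-generation Grubbs catalyst (H2IMes)(PCy3)Cl2Ru=CHPh (10 mol %), toluene (1 mM), 80 °C
Reagents that add atoms: none
Why: Ring-closing metathesis, a reaction type known for closing 2,5-cis-oxolane-bridged medium rings at a trisubstituted alkene: the carbene formed at the C5 vinyl group should close onto the 1,1-disubstituted alkene because the oxolane holds both chains on one face, and the bridged ten-membered ring should only accommodate the Z alkene.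

Step 11
Reactants: 22 the macrocyclic silyl ether
Product: 23 (1R,5Z,7R,8R,9S)-8-ethynyl-7-hydroxy-9-[(4-methoxyphenyl)methoxy]-1,5-dimethyl-11-oxabicyclo[6.2.1]undec-5-en-2-one
Conditions: Bu4NF (3 equiv), THF, 0 °C to rt; H2O work-up
Reagents that add atoms: none
Why: Fluoride should cleave the O–Si bond of the triethylsilyl ether and the C(sp)–Si bond of the silyl alkyne in one operation while the 4-methoxybenzyl ether and the ketone stay; no stereocentre changes.

Step 12
Reactants: 23 the macrocyclic allylic alcohol
Product: 24 (1R,5R,6S,7R,8R,9S)-5,6-epoxy-8-ethynyl-7-hydroxy-9-[(4-methoxyphenyl)methoxy]-1,5-dimethyl-11-oxabicyclo[6.2.1]undecan-2-one (4R,5S epoxide in target numbering)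
Conditions: VO(acac)2 (5 mol %), t-BuOOH (1.5 equiv), CH2Cl2, 0 °C
Reagents that add atoms: tert-butyl hydroperoxide CC(C)(C)OO
Why: Hydroxyl-directed epoxidation by a vanadium alkylperoxide: a model of the ring places the C6–O bond out of the alkene plane on the open face while C7 and the transannular ether oxygen cover the other, so oxygen transfer from vanadium bound to O6 should give the 4R,5S epoxide; this is done before lactonisation because the lactone would turn that face inward.

Step 13
Reactants: 24 the epoxy alcohol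
Product: 25 the 4-methoxybenzyl ether of alcohol 26 (spiro alpha-methylene gamma-lactone closed between C7 and O6)
Conditions: PdI2 (5 mol %), PBu3 (10 mol %), CO (7 atm), MeCN, 70 °C
Reagents that add atoms: carbon monoxide [C-]#[O+]
Why: Palladium-catalysed cyclocarbonylation of a homopropargylic alcohol: the alkoxycarbonyl species formed on divalent palladium from O6 and CO should add cis across the terminal alkyne and protonolysis should release the alpha-methylene gamma-lactone; C6 keeps its configuration because only its O–H bond reacts, and O8 cannot compete while it is an ether.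

Step 14
Reactants: 25 the lactone ether
Product: 26 the C8 alcohol (the target without its 2-methylprop-2-enoyl group)
Conditions: DDQ, CH2Cl2/pH 7 buffer, 0 °C to rt
Reagents that add atoms: none
Why: Oxidative cleavage of the 4-methoxybenzyl ether by hydride abstraction at the electron-rich benzylic carbon should free the C8 alcohol without acid or base, so the epoxide and the methylene lactone should survive.

Step 15
Reactants: 26 the C8 alcohol; 27 2-methylprop-2-enoyl chloride
Product: 28 CNP0241021.1 (target)
Conditions: Et3N, DMAP (cat.), CH2Cl2, 0 °C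
Reagents that add atoms: none
Why: Acylation of the secondary alcohol under nucleophilic catalysis should give the ester with retention at C8, since the C8–O bond is not broken.

Compound list
1 | (4-methoxyphenyl)methanol | COc1ccc(CO)cc1 | starting material
2 | ethenyl acetate (vinyl acetate) | C=COC(C)=O | starting material
3 | 1-[(ethenyloxy)methyl]-4-methoxybenzene | C=COCc1ccc(OC)cc1 | intermediate
4 | ethynyltri(propan-2-yl)silane | C#C[Si](C(C)C)(C(C)C)C(C)C | starting material
5 | oxolane-2,5-dione (succinic anhydride) | O=C1CCC(=O)O1 | starting material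
6 | lithium [tri(propan-2-yl)silyl]acetylide | [Li]C#C[Si](C(C)C)(C(C)C)C(C)C | intermediate (not isolated)
7 | 4-oxo-6-[tri(propan-2-yl)silyl]hex-5-ynoic acid | OC(=O)CCC(=O)C#C[Si](C(C)C)(C(C)C)C(C)C | intermediate
8 | 2-methylpropyl carbonic anhydride of 7 | CC(C)COC(=O)OC(=O)CCC(=O)C#C[Si](C(C)C)(C(C)C)C(C)C | intermediate (not isolated)
9 | 7-diazo-1-[tri(propan-2-yl)silyl]oct-1-yne-3,6-dione | CC(=[N+]=[N-])C(=O)CCC(=O)C#C[Si](C(C)C)(C(C)C)C(C)C | intermediate
10 | six-membered carbonyl ylide (2-methyl-3-oxo-6-silylethynyl-oxan-1-ium-2-ide, rhodium-associated) | C[C-]1[O+]=C(CCC1=O)C#C[Si](C(C)C)(C(C)C)C(C)C | intermediate (not isolated)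
11 | (1R,5S,6S)-6-[(4-methoxyphenyl)methoxy]-1-methyl-5-{[tri(propan-2-yl)silyl]ethynyl}-8-oxabicyclo[3.2.1]octan-2-one | COc1ccc(CO[C@H]2C[C@@]3(C)O[C@]2(C#C[Si](C(C)C)(C(C)C)C(C)C)CCC3=O)cc1 | intermediate
12 | trimethylsilyl enol ether of 11 (C1=C2, target numbering) | COc1ccc(CO[C@H]2C[C@@]3(C)O[C@]2(C#C[Si](C(C)C)(C(C)C)C(C)C)CC=C3O[Si](C)(C)C)cc1 | intermediate (not isolated)
13 | (1R,5S,6S)-6-[(4-methoxyphenyl)methoxy]-1-methyl-5-{[tri(propan-2-yl)silyl]ethynyl}-8-oxabicyclo[3.2.1]oct-3-en-2-one | COc1ccc(CO[C@H]2C[C@@]3(C)O[C@]2(C#C[Si](C(C)C)(C(C)C)C(C)C)C=CC3=O)cc1 | intermediate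
14 | 3-exo,4-exo-dihydroxy derivative of 11 (cis diol) | COc1ccc(CO[C@H]2C[C@@]3(C)O[C@]2(C#C[Si](C(C)C)(C(C)C)C(C)C)[C@H](O)[C@H](O)C3=O)cc1 | intermediate (not isolated)
15 | (2R,4S,5S)-5-formyl-4-[(4-methoxyphenyl)methoxy]-2-methyl-5-{[tri(propan-2-yl)silyl]ethynyl}oxolane-2-carboxylic acid | COc1ccc(CO[C@H]2C[C@](C)(C(=O)O)O[C@]2(C#C[Si](C(C)C)(C(C)C)C(C)C)C=O)cc1 | intermediate
16 | (2R,4S,5S)-5-formyl-N-methoxy-4-[(4-methoxyphenyl)methoxy]-N,2-dimethyl-5-{[tri(propan-2-yl)silyl]ethynyl}oxolane-2-carboxamide | COc1ccc(CO[C@H]2C[C@](C)(C(=O)N(C)OC)O[C@]2(C#C[Si](C(C)C)(C(C)C)C(C)C)C=O)cc1 | intermediate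
17 | iodoethene | C=CI | starting material
18 | (2R,4S,5S)-N-methoxy-4-[(4-methoxyphenyl)methoxy]-N,2-dimethyl-5-{(1R)-1-[(triethylsilyl)oxy]prop-2-en-1-yl}-5-{[tri(propan-2-yl)silyl]ethynyl}oxolane-2-carboxamide | COc1ccc(CO[C@H]2C[C@](C)(C(=O)N(C)OC)O[C@]2(C#C[Si](C(C)C)(C(C)C)C(C)C)[C@H](O[Si](CC)(CC)CC)C=C)cc1 | intermediate
19 | 4-bromo-2-methylbut-1-ene | C=C(C)CCBr | starting material
20 | (3-methylbut-3-en-1-yl)magnesium bromide | C=C(C)CC[Mg]Br | intermediate (not isolated)
21 | 1-[(2R,4S,5S)-4-[(4-methoxyphenyl)methoxy]-2-methyl-5-{(1R)-1-[(triethylsilyl)oxy]prop-2-en-1-yl}-5-{[tri(propan-2-yl)silyl]ethynyl}oxolan-2-yl]-4-methylpent-4-en-1-one | COc1ccc(CO[C@H]2C[C@](C)(C(=O)CCC(C)=C)O[C@]2(C#C[Si](C(C)C)(C(C)C)C(C)C)[C@H](O[Si](CC)(CC)CC)C=C)cc1 | intermediate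
22 | (1R,5Z,7R,8S,9S)-9-[(4-methoxyphenyl)methoxy]-1,5-dimethyl-7-[(triethylsilyl)oxy]-8-{[tri(propan-2-yl)silyl]ethynyl}-11-oxabicyclo[6.2.1]undec-5-en-2-one | COc1ccc(CO[C@H]2C[C@@]3(C)O[C@]2(C#C[Si](C(C)C)(C(C)C)C(C)C)[C@H](O[Si](CC)(CC)CC)/C=C(C)\CCC3=O)cc1 | intermediate
23 | (1R,5Z,7R,8R,9S)-8-ethynyl-7-hydroxy-9-[(4-methoxyphenyl)methoxy]-1,5-dimethyl-11-oxabicyclo[6.2.1]undec-5-en-2-one | COc1ccc(CO[C@H]2C[C@@]3(C)O[C@]2(C#C)[C@H](O)/C=C(C)\CCC3=O)cc1 | intermediate
24 | (1R,5R,6S,7R,8R,9S)-5,6-epoxy-8-ethynyl-7-hydroxy-9-[(4-methoxyphenyl)methoxy]-1,5-dimethyl-11-oxabicyclo[6.2.1]undecan-2-one | COc1ccc(CO[C@H]2C[C@@]3(C)O[C@]2(C#C)[C@H](O)[C@@H]4O[C@]4(C)CCC3=O)cc1 | intermediate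
25 | 4-methoxybenzyl ether of 26 (target skeleton with C8–OCH2C6H4OMe in place of the ester) | COc1ccc(CO[C@H]2C[C@@]3(C)O[C@@]24C(=C)C(=O)O[C@@H]4[C@@H]5O[C@]5(C)CCC3=O)cc1 | intermediate
26 | C8 alcohol (target without the 2-methylprop-2-enoyl group; configuration as in the target) | O[C@H]1C[C@@]2(C)O[C@@]13C(=C)C(=O)O[C@@H]3[C@@H]1O[C@]1(C)CCC2=O | intermediate
27 | 2-methylprop-2-enoyl chloride | C=C(C)C(Cl)=O | starting material
28 | CNP0241021.1 | C=C(C)C(=O)O[C@H]1C[C@@]2(C)O[C@@]13C(=C)C(=O)O[C@@H]3[C@@H]1O[C@]1(C)CCC2=O | target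

Total step count: 15. Longest linear sequence: 14 steps (steps 2 to 15; step 1 is a side branch).

Steps most likely to fail

1. Step 4 (carbonyl-ylide cycloaddition). The ylide may leave rhodium before it meets the vinyl ether, so that enantiofacial control is lost although the exo bicyclic ketone still forms. Fallback (sets out from 9, comes back at 15): the cycloaddition is run with Rh2(OAc)4 or accepted at low enantiomeric purity, and the material is carried through steps 5 and 6. Acid 15 is then freed from its enantiomer by crystallisation of the quinidinium or quininium salt F1 from acetone (the alkaloid is selected so that the drawn enantiomer crystallises), and dilute aqueous acid returns enantiopure 15. Stereocontrol thus rests on classical resolution of the first carboxylic acid in the route, not on the catalyst.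

2. Step 10 (ring-closing metathesis). The ruthenium carbene at the crowded C5 vinyl group may fail to engage the 1,1-disubstituted alkene, so that intermolecular metathesis takes over. Fallback (sets out from 16, comes back at 22): the ring is closed at C5–C6 by an intramolecular Nozaki–Hiyama–Kishi reaction instead. The aldehyde of 16 is masked as the dimethyl acetal F2 (HC(OMe)3, pyridinium tosylate, MeOH). MeMgBr converts the Weinreb amide into the methyl ketone F3. Its only possible enolate (LiN(SiMe3)2, THF, −78 °C) is alkylated with (Z)-3-bromo-1-iodo-2-methylprop-1-ene, which forms C2–C3 and gives the vinyl iodide F4. Mild aqueous acid frees the keto aldehyde F5. CrCl2/NiCl2 with Mn and Et3SiCl at high dilution should then join C5 to C6 and give 22 directly as its silyl ether; the Z geometry comes from the reagent and C6 is set anti to the C7–O bond in the ring-closing event.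

3. Step 12 (directed epoxidation). The macrocycle may react through a conformer that presents the other alkene face to the vanadium-bound peroxide, or the allylic alcohol may be oxidised to the enone instead. Fallback (sets out from 22, comes back at 24): the oxygen is brought in from the opposite face by a halohydrin sequence on the silyl ether. N-bromosuccinimide in aqueous acetone should form the bromonium ion on the exposed face of 22 and water should open it at the tertiary C4 from the other side, giving the bromohydrin F6. K2CO3 in MeOH closes the epoxide F7 by displacement of bromide by the C4 alkoxide with inversion at C5. Bu4NF as in step 11 then gives 24.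

Further compounds
F1 | step 4 | quinidinium or quininium (2R,4S,5S)-5-formyl-4-[(4-methoxyphenyl)methoxy]-2-methyl-5-{[tri(propan-2-yl)silyl]ethynyl}oxolane-2-carboxylate (alkaloid stereocentres left unspecified in the SMILES) | COc1ccc(CO[C@H]2C[C@](C)(C([O-])=O)O[C@]2(C#C[Si](C(C)C)(C(C)C)C(C)C)C=O)cc1.COC1=CC2=C(C=CN=C2C=C1)C(C3CC4CC[NH+]3CC4C=C)O
F2 | step 10 | (2R,4S,5S)-5-(dimethoxymethyl)-N-methoxy-4-[(4-methoxyphenyl)methoxy]-N,2-dimethyl-5-{[tri(propan-2-yl)silyl]ethynyl}oxolane-2-carboxamide | COc1ccc(CO[C@H]2C[C@](C)(C(=O)N(C)OC)O[C@]2(C#C[Si](C(C)C)(C(C)C)C(C)C)C(OC)OC)cc1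
F3 | step 10 | 1-[(2R,4S,5S)-5-(dimethoxymethyl)-4-[(4-methoxyphenyl)methoxy]-2-methyl-5-{[tri(propan-2-yl)silyl]ethynyl}oxolan-2-yl]ethan-1-one | COc1ccc(CO[C@H]2C[C@](C)(C(C)=O)O[C@]2(C#C[Si](C(C)C)(C(C)C)C(C)C)C(OC)OC)cc1
F4 | step 10 | (4Z)-1-[(2R,4S,5S)-5-(dimethoxymethyl)-4-[(4-methoxyphenyl)methoxy]-2-methyl-5-{[tri(propan-2-yl)silyl]ethynyl}oxolan-2-yl]-5-iodo-4-methylpent-4-en-1-one | COc1ccc(CO[C@H]2C[C@](C)(C(=O)CC/C(C)=C\I)O[C@]2(C#C[Si](C(C)C)(C(C)C)C(C)C)C(OC)OC)cc1
F5 | step 10 | (2S,3S,5R)-5-[(4Z)-5-iodo-4-methylpent-4-enoyl]-3-[(4-methoxyphenyl)methoxy]-5-methyl-2-{[tri(propan-2-yl)silyl]ethynyl}oxolane-2-carbaldehyde | COc1ccc(CO[C@H]2C[C@](C)(C(=O)CC/C(C)=C\I)O[C@]2(C#C[Si](C(C)C)(C(C)C)C(C)C)C=O)cc1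
F6 | step 12 | bromohydrin of 22 (C5 bromide, C4 tertiary alcohol, target numbering; silyl groups retained) | COc1ccc(CO[C@H]2C[C@@]3(C)O[C@]2(C#C[Si](C(C)C)(C(C)C)C(C)C)[C@H](O[Si](CC)(CC)CC)[C@@H](Br)[C@](C)(O)CCC3=O)cc1
F7 | step 12 | 4R,5S epoxide of 22 (target numbering; silyl groups retained) | COc1ccc(CO[C@H]2C[C@@]3(C)O[C@]2(C#C[Si](C(C)C)(C(C)C)C(C)C)[C@H](O[Si](CC)(CC)CC)[C@@H]4O[C@]4(C)CCC3=O)cc1
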